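**Plan**

- Retrosynthesis: the dihydrofuran is cut at O–C10 and C(aryl)–C1 (aristolane numbering), giving the symmetric chalcone 16 and aristol-1(10)-ene-8,9-dione 11. Compound 11 comes from (−)-aristolone 9 by oxygenation at C9, 9 from dienone 8 by isopropylidene transfer (C6–C11, C7–C11), and ring B from a Robinson annulation on (3R)-2,3-dimethylcyclohexanone.
- Forward: ring A is bought as 2-methylcyclohexenone; ring B (steps 2–3), the cyclopropane (step 5) and the C9 carbonyl (steps 6–7) follow. The chalcone is made separately (steps 8–10), and the dihydrofuran is closed last by joining the two halves (step 11).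
- Enabling feature: the C1=C10–C9(=O)–C8(=O) ene-1,2-dione across rings A/B is electrophilic at C1 and, once C1 carries the aryl group, becomes a diosphenol that is nucleophilic at C10 directly beside a phenol OH. The 2,6-dihydroxy-4-methoxyphenyl ketone ring has two equivalent OH/C–H pairs, so no protecting or directing group is needed.
- Stereochemistry: C4 by Cu-catalysed asymmetric conjugate addition; C5 by alkylation anti to the C4 methyl (matched auxiliary); C6/C7 by ylide attack anti to the C14 methyl; C1 by axial attack and C10 by the cis-fusion constraint in step 11.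

Key step: step 11

Assumption: the ligand enantiomer in step 1 is the one that gives the 3R ketone, and ene-dione 11 is treated as a kinetically stable tautomer that is used at once.

**Route**

Step 1
Reactants: 1 2-methylcyclohex-2-en-1-one
Product: 2 (3R)-2,3-dimethylcyclohexan-1-one (C2 epimers)
Conditions: Me3Al, CuTC (cat.), Feringa-type BINOL phosphoramidite (cat.), Et2O, −30 °C; aq. NH4Cl
Reagents that add atoms: trimethylaluminium, C[Al](C)C
Why: Copper-catalysed asymmetric conjugate addition of a methyl–aluminium reagent to an α-substituted cyclic enone; the ligand sets C3 (the later C4), and C2 is left as an epimer mixture because it is set again in step 2.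

Step 2
Reactants: 2 (3R)-2,3-dimethylcyclohexan-1-one; 3 methyl vinyl ketone
Product: 6 (2S,3R)-2,3-dimethyl-2-(3-oxobutyl)cyclohexan-1-one, via imine 4 (not isolated), via keto imine 5 (not isolated)
Conditions: (S)-1-phenylethylamine, TsOH (cat.), toluene, reflux, Dean–Stark; then 3, THF, rt to 40 °C; then 20% aq. AcOH, rt
Reagents that add atoms: none
Why: d'Angelo–Pfau Michael reaction of a chiral imine, in which the more substituted secondary enamine tautomer adds to the enone through an aza-ene-like transition state anti to the C3 methyl (reinforced by the (S)-auxiliary), so the quaternary centre (later C5) forms with the two methyls cis.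

Step 3
Reactants: 6 (2S,3R)-2,3-dimethyl-2-(3-oxobutyl)cyclohexan-1-one
Product: 7 (4aS,5R)-4a,5-dimethyl-4,4a,5,6,7,8-hexahydronaphthalen-2(3H)-one
Conditions: NaOMe (cat.), MeOH, 60 °C
Reagents that add atoms: none
Why: Intramolecular aldol condensation of the 1,5-diketone (second half of the Robinson annulation) closes ring B as the conjugated octalone without touching either stereocentre.

Step 4
Reactants: 7 (4aS,5R)-4a,5-dimethyl-4,4a,5,6,7,8-hexahydronaphthalen-2(3H)-one
Product: 8 (4aR,5R)-4a,5-dimethyl-5,6,7,8-tetrahydronaphthalen-2(4aH)-one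
Conditions: DDQ, dioxane, reflux
Reagents that add atoms: none
Why: DDQ dehydrogenation of a 4-en-3-one-type octalone under neutral conditions should give the cross-conjugated dienone, as with 10-methyloctalones and Δ4-3-keto steroids; no stereocentre is touched (the descriptor at C4a changes only by priority).

Step 5
Reactants: 8 (4aR,5R)-4a,5-dimethyl-5,6,7,8-tetrahydronaphthalen-2(4aH)-one
Product: 9 (−)-aristolone [(1aR,7R,7aR,7bS)-1,1,7,7a-tetramethyl-1,1a,4,5,6,7,7a,7b-octahydro-2H-cyclopropa[a]naphthalen-2-one]
Conditions: i-PrPh2S+ BF4−, LDA, DME, −78 °C; then 8, −78 to −20 °C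
Reagents that add atoms: isopropyldiphenylsulfonium tetrafluoroborate, CC(C)[S+](c1ccccc1)c1ccccc1.F[B-](F)(F)F
Why: Corey-type isopropylidene transfer (conjugate addition of the sulfonium ylide, then 3-exo-tet closure) should take place at the disubstituted CH=CH bond rather than at the fully substituted C10, and on the face anti to the angular C14 methyl, which sets C6 and C7.

Step 6
Reactants: 9 (−)-aristolone
Product: 10 (9ξ)-9-hydroxyaristol-1(10)-en-8-one
Conditions: KHMDS, THF, −78 to −40 °C; then 2-(phenylsulfonyl)-3-phenyloxaziridine, −78 °C; aq. NH4Cl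
Reagents that add atoms: 2-(phenylsulfonyl)-3-phenyloxaziridine, O=S(=O)(N1OC1c1ccccc1)c1ccccc1
Why: Only the γ-hydrogens at C1 can be removed (C7–H is a cyclopropane ring-fusion hydrogen), and the extended enolate should be hydroxylated at its α-carbon C9 by the Davis reagent to give the β,γ-unsaturated ketol; the C9 configuration is not controlled and is destroyed in step 7.

Step 7
Reactants: 10 (9ξ)-9-hydroxyaristol-1(10)-en-8-one
Product: 11 aristol-1(10)-ene-8,9-dione
Conditions: Dess–Martin periodinane, NaHCO3, CH2Cl2, 0 °C; short neutral silica pad; used at once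
Reagents that add atoms: none
Why: Dess–Martin oxidation of a secondary allylic α-ketol under buffered, neutral conditions should give the conjugated ene-1,2-dione without giving the C9 carbonyl a chance to enolise toward C2.

Step 8
Reactants: 12 1-(2,6-dihydroxy-4-methoxyphenyl)ethan-1-one
Product: 13 1-[2-hydroxy-4-methoxy-6-(methoxymethoxy)phenyl]ethan-1-one
Conditions: MOMCl (1.1 equiv), i-Pr2NEt, CH2Cl2, 0 °C to rt
Reagents that add atoms: chloromethyl methyl ether, COCCl
Why: O-alkylation stops after one hydroxyl because the remaining one is chelated to the ketone, and the two hydroxyls of 12 are equivalent.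

Step 9
Reactants: 13 1-[2-hydroxy-4-methoxy-6-(methoxymethoxy)phenyl]ethan-1-one; 14 4-methoxybenzaldehyde
Product: 15 (E)-1-[2-hydroxy-4-methoxy-6-(methoxymethoxy)phenyl]-3-(4-methoxyphenyl)prop-2-en-1-one
Conditions: KOH (aq.), EtOH, rt
Reagents that add atoms: none
Why: Claisen–Schmidt condensation, whose E1cB dehydration gives the E-enone, while the MOM ether survives base and blocks one of the two flavanone-forming hydroxyls.

Step 10
Reactants: 15 (E)-1-[2-hydroxy-4-methoxy-6-(methoxymethoxy)phenyl]-3-(4-methoxyphenyl)prop-2-en-1-one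
Product: 16 (E)-1-(2,6-dihydroxy-4-methoxyphenyl)-3-(4-methoxyphenyl)prop-2-en-1-one
Conditions: 3 M HCl, MeOH, 40 °C, short reaction time
Reagents that add atoms: none
Why: Acid-catalysed acetal exchange transfers the methoxymethyl group to methanol under conditions mild enough to leave the chalcone uncyclised.

Step 11
Reactants: 11 aristol-1(10)-ene-8,9-dione; 16 (E)-1-(2,6-dihydroxy-4-methoxyphenyl)-3-(4-methoxyphenyl)prop-2-en-1-one
Product: 18 target chalcone–aristolane hybrid (1R,4R,5R,6S,7R,10S in aristolane numbering), via diosphenol adduct 17 (not isolated)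
Conditions: Sc(OTf)3 (10 mol%), 4 Å MS, CH2Cl2/MeCN, −20 to 0 °C; then K2CO3, I2 (1.1 equiv), MeCN, 0 °C to rt, dark; aq. Na2S2O3
Reagents that add atoms: none
Why: Proposed new method: Sc(III) chelates the 8,9-dione, and the nuclear carbon between OH and OMe of 16 adds to C1 of the C1=C10–C9=O enone to leave diosphenol 17 (C9 enol, nucleophilic at C10) with a phenol OH held next to C10, the closest known reaction being the Lewis-acid Friedel–Crafts alkylation of phenols with β,γ-unsaturated α-keto esters. Hypoiodite from I2/K2CO3 then oxidises the enolate of 17 at C10 (C- or O-iodinated enol equivalent) and the tethered phenoxide oxygen displaces iodide, the closest known reaction being the hypoiodite oxidative cycloetherification of keto-phenols to 2-acyl-2,3-dihydrobenzofurans, which tolerates fully substituted α-carbons. The five-membered ring therefore closes in a 5-exo mode by O–C10 bond formation after the intermolecular C–C bond, i.e. a formal oxidative (3+2) annulation of a phenol C–H/O–H pair across C1=C10. C1 is controlled by the substrate: attack is axial on the ring-A half-chair, parallel to the enone π system, which puts the aryl group on the α face syn to the axial C14 methyl (the analogue of 6β attack on Δ4-3-keto steroids). C10 is controlled by the tether, since oxygen can only reach the face of C10 on which its aryl group sits (cis ring fusion), and the opposite β face is in addition screened by the endo methyl of the cyclopropane. The step needs C1 rather than C2 attack, C- rather than O-alkylation, and oxidation of the enol rather than of the free nuclear C–H of the chalcone; acid catalysis on the intact, chelated ene-dione at low temperature secures the first two, and the higher reducing power of the diosphenolate together with the intramolecular ring closure secures the third.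

**Compound list**

1 | 2-methylcyclohex-2-en-1-one | CC1=CCCCC1=O | starting material
2 | (3R)-2,3-dimethylcyclohexan-1-one (C2 epimers) | O=C1CCC[C@@H](C)C1C | intermediate
3 | methyl vinyl ketone (but-3-en-2-one) | C=CC(C)=O | starting material
4 | (S)-N-[(3R)-2,3-dimethylcyclohexylidene]-1-phenylethanamine (imine) | C[C@H](N=C1CCC[C@@H](C)C1C)c1ccccc1 | intermediate
5 | (S)-N-[(2S,3R)-2,3-dimethyl-2-(3-oxobutyl)cyclohexylidene]-1-phenylethanamine (keto imine) | C[C@H](N=C1CCC[C@@H](C)[C@]1(C)CCC(C)=O)c1ccccc1 | intermediate
6 | (2S,3R)-2,3-dimethyl-2-(3-oxobutyl)cyclohexan-1-one | CC(=O)CC[C@@]1(C)[C@H](C)CCCC1=O | intermediate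
7 | (4aS,5R)-4a,5-dimethyl-4,4a,5,6,7,8-hexahydronaphthalen-2(3H)-one | C12=CC(=O)CC[C@@]1(C)[C@H](C)CCC2 | intermediate
8 | (4aR,5R)-4a,5-dimethyl-5,6,7,8-tetrahydronaphthalen-2(4aH)-one | C12=CC(=O)C=C[C@@]1(C)[C@H](C)CCC2 | intermediate
9 | (−)-aristolone, (1aR,7R,7aR,7bS)-1,1,7,7a-tetramethyl-1,1a,4,5,6,7,7a,7b-octahydro-2H-cyclopropa[a]naphthalen-2-one | C12=CC(=O)[C@@H]3[C@@H](C3(C)C)[C@@]1(C)[C@H](C)CCC2 | intermediate
10 | (9ξ)-9-hydroxyaristol-1(10)-en-8-one (4R,5R,6S,7R; C9 epimers) | OC1C(=O)[C@@H]2[C@@H](C2(C)C)[C@@]3(C)[C@H](C)CCC=C13 | intermediate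
11 | aristol-1(10)-ene-8,9-dione, (1aR,7R,7aR,7bS)-1,1,7,7a-tetramethyl-1a,5,6,7,7a,7b-hexahydro-1H-cyclopropa[a]naphthalene-2,3-dione | O=C1C(=O)[C@@H]2[C@@H](C2(C)C)[C@@]3(C)[C@H](C)CCC=C13 | intermediate
12 | 1-(2,6-dihydroxy-4-methoxyphenyl)ethan-1-one | CC(=O)c1c(O)cc(OC)cc1O | starting material
13 | 1-[2-hydroxy-4-methoxy-6-(methoxymethoxy)phenyl]ethan-1-one | CC(=O)c1c(O)cc(OC)cc1OCOC | intermediate
14 | 4-methoxybenzaldehyde | COc1ccc(C=O)cc1 | starting material
15 | (E)-1-[2-hydroxy-4-methoxy-6-(methoxymethoxy)phenyl]-3-(4-methoxyphenyl)prop-2-en-1-one | COCOc1cc(OC)cc(O)c1C(=O)/C=C/c1ccc(OC)cc1 | intermediate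
16 | (E)-1-(2,6-dihydroxy-4-methoxyphenyl)-3-(4-methoxyphenyl)prop-2-en-1-one | COc1ccc(/C=C/C(=O)c2c(O)cc(OC)cc2O)cc1 | intermediate
17 | (1S)-1-{2,4-dihydroxy-6-methoxy-3-[(E)-3-(4-methoxyphenyl)acryloyl]phenyl}-9-hydroxyaristol-9-en-8-one (aryl α at C1; diosphenol adduct) | COc1ccc(/C=C/C(=O)c2c(O)cc(OC)c(c2O)[C@H]2CC[C@@H](C)[C@]3(C)[C@H]4[C@@H](C(=O)C(O)=C23)C4(C)C)cc1 | intermediate
18 | target: 2'-hydroxy-4,4'-dimethoxychalcone whose C5' and C6'–O are cis-fused as a dihydrofuran onto C1 and C10 of aristolane-8,9-dione, (1R,4R,5R,6S,7R,10S) | COc1ccc(/C=C/C(=O)c2c(O)cc(OC)c3c2O[C@]24C(=O)C(=O)[C@@H]5[C@@H](C5(C)C)[C@@]2(C)[C@H](C)CC[C@H]34)cc1 | target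

**Step count**

Total: 11 steps. Longest linear sequence: 8 steps (steps 1–7, then step 11).

**Steps most likely to fail**

1. Step 11 (Proposed new method). The oxidant may be diverted to iodination of the still unsubstituted nuclear carbon of the electron-rich chalcone ring, or the free 2',6'-dihydroxychalcone may cyclise onto its own enone, before the hindered C10–O bond forms. The fallback uses known reactions in separate operations and builds the chalcone last; it sets out from 11 and 12. Sc(OTf)3-catalysed Friedel–Crafts conjugate addition of acetophenone 12 to 11 gives, after isolation, the diosphenol 1α-(3-acetyl-2,4-dihydroxy-6-methoxyphenyl)-9-hydroxyaristol-9-en-8-one F1. Catalytic hypoiodite cycloetherification (Bu4NI cat., t-BuOOH, EtOAc, rt), which the acetophenone tolerates, closes the dihydrofuran to the acetyl analogue of the target F2. Claisen–Schmidt condensation of F2 with 14 (KOH, EtOH, 0 °C to rt, short contact time to spare the α-dione) then comes back to the route at 18.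

2. Step 7. The new C9 carbonyl may enolise toward C2 during oxidation or filtration, which moves the C1=C10 bond out of conjugation and leaves the unreactive ring-A dienol instead of the ene-dione. The fallback avoids a free ene-dione and sets out from 10. Base-mediated α-ketol transposition (DBU cat., toluene, rt) gives the conjugated (8ξ)-8-hydroxyaristol-1(10)-en-9-one F3, a chelating α'-hydroxy enone. Sc(OTf)3-catalysed Friedel–Crafts conjugate addition of 16 to F3 gives the 1α-aryl-8-hydroxyaristolan-9-one F4 (C8 and C10 not defined; both are reset). Oxidation of its ketol with Cu(OAc)2 (MeOH/AcOH) gives the 8,9-dione, isolated as its enol, so the fallback comes back to the route at 17, which is closed to 18 with I2/K2CO3 as in the second half of step 11.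

3. Step 5. The bulky tertiary ylide may deprotonate the dienone at its γ-position or add to the carbonyl instead of adding to the β-carbon next to the quaternary centre. The fallback sets out from 8. 1,3-Dipolar cycloaddition of 2-diazopropane (from acetone hydrazone and HgO, Et2O, −30 °C) to the disubstituted C=C bond, anti to the angular methyl, gives the 3,3-dimethyl-1-pyrazoline adduct of 8 F5 (C6–CMe2–N=N–C7, β face). Photolysis (Pyrex, Et2O, 0 °C) extrudes nitrogen and comes back to the route at 9.

**Further compounds**

F1 | step 11 | 1α-(3-acetyl-2,4-dihydroxy-6-methoxyphenyl)-9-hydroxyaristol-9-en-8-one | CC(=O)c1c(O)cc(OC)c(c1O)[C@H]1CC[C@@H](C)[C@]2(C)[C@H]3[C@@H](C(=O)C(O)=C12)C3(C)C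
F2 | step 11 | acetyl analogue of 18 (acetyl in place of the 4-methoxycinnamoyl group; 1R,4R,5R,6S,7R,10S) | CC(=O)c1c(O)cc(OC)c2c1O[C@]13C(=O)C(=O)[C@@H]4[C@@H](C4(C)C)[C@@]1(C)[C@H](C)CC[C@H]23
F3 | step 7 | (8ξ)-8-hydroxyaristol-1(10)-en-9-one | O=C1C(O)[C@@H]2[C@@H](C2(C)C)[C@@]3(C)[C@H](C)CCC=C13
F4 | step 7 | 1α-{2,4-dihydroxy-6-methoxy-3-[(E)-3-(4-methoxyphenyl)acryloyl]phenyl}-8-hydroxyaristolan-9-one (8ξ,10ξ) | COc1ccc(/C=C/C(=O)c2c(O)cc(OC)c(c2O)[C@H]2CC[C@@H](C)[C@]3(C)[C@H]4[C@@H](C(O)C(=O)C23)C4(C)C)cc1
F5 | step 5 | 3,3-dimethyl-1-pyrazoline adduct of 8 (C6–CMe2–N=N–C7 on the β face) | C12=CC(=O)[C@H]3N=NC(C)(C)[C@H]3[C@@]1(C)[C@H](C)CCC2
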